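**Retrosynthetic overview**

- Labels: ring A = 2,6-dimethoxyphenyl on ketone carbon K1. Ring B = central ring with K1 on B1, OH on B2, H on B3, CH3 on B4, OCH3 on B5 and the CH2 carbon Cα on B6. K2 = ketone carbon of the Cα–C(=O) arm. Ring C = second central ring with K2 on C1, OCH3 on C2, CH3 on C3, H on C4, OH on C5 and aroyl carbon K3 on C6. Ring D = 2,6-dimethoxyphenyl on K3.
- Feature used: K1 and K2 are the two ends of a 1,5-dicarbonyl unit K1–B1–B6–Cα–K2. A K1=K2 double bond turns this unit into a 3-aryl-1H-indene, so both carbonyl groups are released together by cleaving that one double bond.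
- Disconnections, backwards: the two O-benzyl groups (on B2 and C5); the K2 and K3 carbonyls from carbinols; C1–K2 by addition of a ring C aryl-metal (K3 carried as a carbinol alkoxide) to an arylacetaldehyde; that aldehyde and the K1 ketone by ozonolysis of the indene; the indene from benzylic alcohol 6 and alkyne 8 by FeCl3-catalysed [3+2] annulation (bonds Cα–K2 and K1–B1).
- Ring order: all four benzene rings are bought. The only ring made is the five-membered ring of the indene (step 6), and it is opened again in step 7. Rings B and C both come from phenol 3.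

Key step: step 6

Remark (assumption): the carbinol centres of 17, 20 and F6 and the ozonide 12 are formed without stereocontrol and are written without stereodescriptors, because each of these centres becomes a carbonyl carbon. The target has no stereocentre.

**Route**

Step 1
Reactants: 1 2-methylhydroquinone; 2 benzyl bromide
Product: 3 4-(benzyloxy)-2-methylphenol
Conditions: K2CO3 (1 equiv), 2 (1 equiv), acetone, reflux, N2
Reagents that add atoms: none
Why: Williamson ether synthesis in which the C4 hydroxyl, which has no ortho substituent and is the slightly more acidic one, should be alkylated preferentially, the regioisomer and the bis-ether being removed by chromatography.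

Step 2
Reactants: 3 4-(benzyloxy)-2-methylphenol
Product: 4 5-(benzyloxy)-2-hydroxy-3-methylbenzaldehyde
Conditions: MgCl2, Et3N, (CH2O)n, MeCN, reflux; then 1 M HCl
Reagents that add atoms: paraformaldehyde (as formaldehyde), C=O
Why: Magnesium-mediated ortho-formylation of a phenol (Casnati–Skattebøl), in which the magnesium phenoxide delivers formaldehyde to the only free ortho position and excess formaldehyde acts as the hydride acceptor that brings the new carbon to the aldehyde level.

Step 3
Reactants: 4 5-(benzyloxy)-2-hydroxy-3-methylbenzaldehyde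
Product: 5 5-(benzyloxy)-2-methoxy-3-methylbenzaldehyde
Conditions: MeI, K2CO3, DMF, rt
Reagents that add atoms: iodomethane, CI
Why: Williamson O-methylation of the phenol, which leaves the aldehyde and the benzyl ether untouched.

Step 4
Reactants: 5 5-(benzyloxy)-2-methoxy-3-methylbenzaldehyde
Product: 6 [5-(benzyloxy)-2-methoxy-3-methylphenyl]methanol
Conditions: NaBH4, MeOH/THF, 0 °C
Reagents that add atoms: none
Why: Hydride reduction of an aromatic aldehyde to the primary benzylic alcohol, with the ethers inert to NaBH4.

Step 5
Reactants: 7 2,6-dimethoxybenzaldehyde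
Product: 8 2-ethynyl-1,3-dimethoxybenzene
Conditions: dimethyl (1-diazo-2-oxopropyl)phosphonate, K2CO3, MeOH, rt
Reagents that add atoms: dimethyl (1-diazo-2-oxopropyl)phosphonate, COP(=O)(OC)C(=[N+]=[N-])C(C)=O
Why: Seyferth–Gilbert homologation in the Ohira–Bestmann form, in which methanolysis of the acetyl group releases the diazomethylphosphonate anion, this anion olefinates the non-enolisable aldehyde, and loss of N2 with a 1,2-hydrogen shift gives the terminal alkyne.

Step 6
Reactants: 6 [5-(benzyloxy)-2-methoxy-3-methylphenyl]methanol; 8 2-ethynyl-1,3-dimethoxybenzene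
Product: 11 4-(benzyloxy)-3-(2,6-dimethoxyphenyl)-7-methoxy-6-methyl-1H-indene, via benzylic cation 9 (not isolated), via vinyl cation 10 (not isolated)
Conditions: FeCl3 (10 mol%), 4 Å MS, CH3NO2, 50 °C; 6 added slowly to 8 (2 equiv)
Reagents that add atoms: none
Why: FeCl3 turns the primary hydroxyl of 6 into a leaving group and gives benzylic cation 9, supported by the B5 methoxy oxygen (less than in a plain ortho-anisyl cation, because the flanking B4 methyl hinders coplanarity, hence the warm nitromethane); 9 is captured by the terminal carbon of alkyne 8 (Cα–K2 bond), which puts the charge of vinyl cation 10 on the carbon that bears ring A. Cation 10 then alkenylates B1 (K1–B1 bond) and loss of a proton restores ring B, so the overall change is a dehydrative formal [3+2] annulation; the closest known reaction type is the FeCl3-catalysed benzylation–cyclisation of benzylic alcohols with aryl alkynes to 3-aryl-1H-indenes, shown mostly for secondary alcohols, with an electron-rich primary alcohol at the edge of that scope. The five-membered ring closes by an intramolecular Friedel–Crafts alkenylation, a 5-endo-type attack of the arene on the in-plane empty orbital of the linear cation, so that the new C=C bond lies inside the ring between K1 and K2. No stereocentre is formed. The step needs Markovnikov orientation on the alkyne, secured by the aryl-stabilised cation 10; capture of 9 by the alkyne and not by an arene, helped by the excess of 8 and the slow addition of 6; and closure at B1, which is the only free position ortho to Cα and is activated by the ortho benzyloxy and para methyl groups. The molecular sieves take up the water that is set free, so that neither 10 nor 8 is hydrated.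

Step 7
Reactants: 11 4-(benzyloxy)-3-(2,6-dimethoxyphenyl)-7-methoxy-6-methyl-1H-indene
Product: 13 2-[3-(benzyloxy)-2-(2,6-dimethoxybenzoyl)-6-methoxy-5-methylphenyl]acetaldehyde, via ozonide 12 (not isolated)
Conditions: O3, CH2Cl2, −78 °C (Sudan Red 7B end point); then PPh3, −78 °C to rt
Reagents that add atoms: ozone, [O-][O+]=O
Why: Ozonolysis (Criegee mechanism) with reductive work-up, in which the small ozone molecule should reach the trisubstituted C2=C3 bond beside the twisted ring A and react with it faster than with the alkoxyarenes when dosing stops at the indicator end point, and PPh3 reduces ozonide 12 to the K1 ketone and the CH2CHO arm.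

Step 8
Reactants: 3 4-(benzyloxy)-2-methylphenol
Product: 14 4-(benzyloxy)-2-bromo-6-methylphenol
Conditions: NBS, iPr2NH (cat), CH2Cl2, 0 °C
Reagents that add atoms: N-bromosuccinimide, BrN1C(=O)CCC1=O
Why: Electrophilic aromatic bromination directed by the free phenol, whose para position is blocked, so that the one free ortho position should be brominated in preference to the positions ortho to the weaker benzyloxy donor.

Step 9
Reactants: 14 4-(benzyloxy)-2-bromo-6-methylphenol
Product: 15 5-(benzyloxy)-1-bromo-2-methoxy-3-methylbenzene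
Conditions: MeI, K2CO3, DMF, rt
Reagents that add atoms: iodomethane, CI
Why: Williamson O-methylation of the phenol, to which the aryl bromide and the benzyl ether are inert.

Step 10
Reactants: 15 5-(benzyloxy)-1-bromo-2-methoxy-3-methylbenzene; 7 2,6-dimethoxybenzaldehyde
Product: 17 [6-(benzyloxy)-2-bromo-3-methoxy-4-methylphenyl](2,6-dimethoxyphenyl)methanol (racemic), via aryllithium 16 (not isolated)
Conditions: LiN(iPr)2, THF, −78 °C; then 7, −78 °C; aq NH4Cl
Reagents that add atoms: none
Why: Directed ortho-metalation, in which the ring hydrogen flanked by bromine and the benzyloxy group is the most acidic and is removed by LiN(iPr)2 at −78 °C, where the ortho-bromo aryllithium 16 does not yet lose LiBr, and 16 then adds to the non-enolisable aldehyde 7 to give the racemic carbinol.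

Step 11
Reactants: 17 [6-(benzyloxy)-2-bromo-3-methoxy-4-methylphenyl](2,6-dimethoxyphenyl)methanol; 13 2-[3-(benzyloxy)-2-(2,6-dimethoxybenzoyl)-6-methoxy-5-methylphenyl]acetaldehyde
Product: 20 1-{3-(benzyloxy)-2-[(2,6-dimethoxyphenyl)(hydroxy)methyl]-6-methoxy-5-methylphenyl}-2-[3-(benzyloxy)-2-(2,6-dimethoxybenzoyl)-6-methoxy-5-methylphenyl]ethan-1-ol (mixture of diastereomers), via dilithio species 18 (not isolated), via organocerium reagent 19 (not isolated)
Conditions: 17 (1.5 equiv), n-BuLi (2 equiv per 17), THF, −78 °C; CeCl3 (anhydrous), −78 °C; then 13, −78 to −40 °C; aq NH4Cl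
Reagents that add atoms: none
Why: Deprotonation of the hydroxyl and bromine–lithium exchange give dianion 18, transmetalation to the weakly basic organocerium reagent 19 favours 1,2-addition to the enolisable aldehyde of 13 over deprotonation at Cα, and the shielded tetra-ortho-substituted K1 ketone is left alone; the new carbinol centre is formed without control, which does not matter because it is oxidised in step 12.

Step 12
Reactants: 20 the diol from step 11
Product: 21 1,2-bis[3-(benzyloxy)-2-(2,6-dimethoxybenzoyl)-6-methoxy-5-methylphenyl]ethan-1-one (O,O'-dibenzyl acredinone B)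
Conditions: Dess–Martin periodinane (3 equiv), pyridine, CH2Cl2, 0 °C to rt
Reagents that add atoms: none
Why: Dess–Martin oxidation of both secondary benzylic alcohols, buffered with pyridine so that neither acid-induced ionisation of the K3 carbinol nor base-induced aldol closure between Cα and K3 should interfere.

Step 13
Reactants: 21 O,O'-dibenzyl acredinone B
Product: 22 acredinone B, 1,2-bis[2-(2,6-dimethoxybenzoyl)-3-hydroxy-6-methoxy-5-methylphenyl]ethan-1-one
Conditions: H2 (1 atm), Pd/C, EtOAc, rt
Reagents that add atoms: none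
Why: Hydrogenolysis of the two aryl benzyl ethers over palladium on carbon, which should be much faster than reduction of the hindered diaryl ketones K1 and K3 or of the aryl benzyl ketone K2, so that the reaction is stopped at complete debenzylation.

**Compound list**

1 | 2-methylhydroquinone | Cc1cc(O)ccc1O | starting material
2 | benzyl bromide | BrCc1ccccc1 | starting material
3 | 4-(benzyloxy)-2-methylphenol | Cc1cc(OCc2ccccc2)ccc1O | intermediate
4 | 5-(benzyloxy)-2-hydroxy-3-methylbenzaldehyde | O=Cc1cc(OCc2ccccc2)cc(C)c1O | intermediate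
5 | 5-(benzyloxy)-2-methoxy-3-methylbenzaldehyde | O=Cc1cc(OCc2ccccc2)cc(C)c1OC | intermediate
6 | [5-(benzyloxy)-2-methoxy-3-methylphenyl]methanol | OCc1cc(OCc2ccccc2)cc(C)c1OC | intermediate
7 | 2,6-dimethoxybenzaldehyde | COc1cccc(OC)c1C=O | starting material
8 | 2-ethynyl-1,3-dimethoxybenzene | C#Cc1c(OC)cccc1OC | intermediate
9 | [5-(benzyloxy)-2-methoxy-3-methylphenyl]methylium (benzylic cation, not isolated) | [CH2+]c1cc(OCc2ccccc2)cc(C)c1OC | intermediate
10 | 3-[5-(benzyloxy)-2-methoxy-3-methylphenyl]-1-(2,6-dimethoxyphenyl)prop-1-en-1-ylium (vinyl cation, not isolated) | COc1cccc(OC)c1[C+]=CCc1cc(OCc2ccccc2)cc(C)c1OC | intermediate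
11 | 4-(benzyloxy)-3-(2,6-dimethoxyphenyl)-7-methoxy-6-methyl-1H-indene | COc1cccc(OC)c1C1=CCc2c(OC)c(C)cc(OCc3ccccc3)c21 | intermediate
12 | secondary ozonide of 11: 1,2,4-trioxolane whose O–O bridge and ether oxygen join the former indene C2 and C3 (racemic, not isolated) | COc1cccc(OC)c1C23OOC(O2)Cc2c(OC)c(C)cc(OCc4ccccc4)c23 | intermediate
13 | 2-[3-(benzyloxy)-2-(2,6-dimethoxybenzoyl)-6-methoxy-5-methylphenyl]acetaldehyde | COc1cccc(OC)c1C(=O)c1c(OCc2ccccc2)cc(C)c(OC)c1CC=O | intermediate
14 | 4-(benzyloxy)-2-bromo-6-methylphenol | Cc1cc(OCc2ccccc2)cc(Br)c1O | intermediate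
15 | 5-(benzyloxy)-1-bromo-2-methoxy-3-methylbenzene | COc1c(C)cc(OCc2ccccc2)cc1Br | intermediate
16 | [6-(benzyloxy)-2-bromo-3-methoxy-4-methylphenyl]lithium (not isolated) | [Li]c1c(Br)c(OC)c(C)cc1OCc1ccccc1 | intermediate
17 | [6-(benzyloxy)-2-bromo-3-methoxy-4-methylphenyl](2,6-dimethoxyphenyl)methanol (racemic) | COc1cccc(OC)c1C(O)c1c(Br)c(OC)c(C)cc1OCc1ccccc1 | intermediate
18 | lithium [6-(benzyloxy)-2-lithio-3-methoxy-4-methylphenyl](2,6-dimethoxyphenyl)methanolate (not isolated) | COc1cccc(OC)c1C(O[Li])c1c([Li])c(OC)c(C)cc1OCc1ccccc1 | intermediate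
19 | lithium [6-(benzyloxy)-2-(dichloroceryl)-3-methoxy-4-methylphenyl](2,6-dimethoxyphenyl)methanolate (not isolated) | COc1cccc(OC)c1C(O[Li])c1c([Ce](Cl)Cl)c(OC)c(C)cc1OCc1ccccc1 | intermediate
20 | 1-{3-(benzyloxy)-2-[(2,6-dimethoxyphenyl)(hydroxy)methyl]-6-methoxy-5-methylphenyl}-2-[3-(benzyloxy)-2-(2,6-dimethoxybenzoyl)-6-methoxy-5-methylphenyl]ethan-1-ol (mixture of diastereomers) | COc1cccc(OC)c1C(=O)c1c(OCc2ccccc2)cc(C)c(OC)c1CC(O)c1c(OC)c(C)cc(OCc2ccccc2)c1C(O)c1c(OC)cccc1OC | intermediate
21 | 1,2-bis[3-(benzyloxy)-2-(2,6-dimethoxybenzoyl)-6-methoxy-5-methylphenyl]ethan-1-one | COc1cccc(OC)c1C(=O)c1c(OCc2ccccc2)cc(C)c(OC)c1CC(=O)c1c(OC)c(C)cc(OCc2ccccc2)c1C(=O)c1c(OC)cccc1OC | intermediate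
22 | acredinone B, 1,2-bis[2-(2,6-dimethoxybenzoyl)-3-hydroxy-6-methoxy-5-methylphenyl]ethan-1-one | COc1cccc(OC)c1C(=O)c1c(O)cc(C)c(OC)c1CC(=O)c1c(OC)c(C)cc(O)c1C(=O)c1c(OC)cccc1OC | target

**Step count**

Total: 13 steps. Longest linear sequence: 9 steps (1, 2, 3, 4, 6, 7, 11, 12, 13).

**Steps most likely to fail**

Step 6. Ionisation of the primary benzylic alcohol may be too slow, because the B5 methoxy group is flanked on both sides and cannot lie fully in plane. In that case several processes could outrun indene formation: self-benzylation of the electron-rich arenes, hydration of the alkyne, capture of the vinyl cation by water or by the B5 methoxy oxygen (demethylative closure to a 4H-chromene), and benzyl transfer from the ether under FeCl3. The fallback sets out from aldehyde 5 and comes back at indene 11; it builds the five-membered ring as an indanone and attaches ring A last. Reductive Knoevenagel alkylation of Meldrum's acid with 5 (L-proline cat, Hantzsch ester, EtOH) should give 5-{[5-(benzyloxy)-2-methoxy-3-methylphenyl]methyl}-2,2-dimethyl-1,3-dioxane-4,6-dione F1. Sc(OTf)3-catalysed intramolecular Friedel–Crafts acylation of F1 in CH3NO2 at 100 °C should close the K1–B1 bond with loss of acetone and CO2 and give 7-(benzyloxy)-4-methoxy-5-methyl-2,3-dihydro-1H-inden-1-one F2. KN(SiMe3)2 and PhNTf2 in THF at −78 °C should convert F2 into 4-(benzyloxy)-7-methoxy-6-methyl-1H-inden-3-yl trifluoromethanesulfonate F3. Suzuki–Miyaura coupling of F3 with (2,6-dimethoxyphenyl)boronic acid (Pd(OAc)2, SPhos, K3PO4, toluene/H2O) should then give 11.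

Step 11. The di-ortho-substituted aryl-metal may act as a base and remove a proton from the doubly activated Cα of 13 (enolisation) faster than it adds to the aldehyde, or the addition may be so slow for steric reasons that 13 decays. The fallback sets out from 13 and comes back at 21; it moves the electrophile to the carboxylic acid level, so that the K2 ketone is formed directly by acyl substitution. Pinnick oxidation of 13 (NaClO2, NaH2PO4, 2-methylbut-2-ene, t-BuOH/H2O) should give 2-[3-(benzyloxy)-2-(2,6-dimethoxybenzoyl)-6-methoxy-5-methylphenyl]acetic acid F4. Amide coupling with MeNHOMe·HCl (EDC, HOBt, iPr2NEt, CH2Cl2) should give the Weinreb amide 2-[3-(benzyloxy)-2-(2,6-dimethoxybenzoyl)-6-methoxy-5-methylphenyl]-N-methoxy-N-methylacetamide F5, whose Cα hydrogens are far less acidic than those of the aldehyde. Dianion 18, made from 17 and n-BuLi as in step 11 but without cerium, should add to F5 and give after work-up 1-{3-(benzyloxy)-2-[(2,6-dimethoxyphenyl)(hydroxy)methyl]-6-methoxy-5-methylphenyl}-2-[3-(benzyloxy)-2-(2,6-dimethoxybenzoyl)-6-methoxy-5-methylphenyl]ethan-1-one F6. Dess–Martin periodinane with pyridine then oxidises the remaining K3 carbinol to give 21.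

Step 7. Ozone may attack the electron-rich alkoxyarenes or the benzylic ether CH2 before the hindered alkene is fully consumed, or the hindered ozonide may resist reduction. The fallback sets out from 11 and comes back at 13; it replaces ozonolysis by a two-stage glycol cleavage. Dihydroxylation with OsO4 (cat) and NMO in acetone/H2O should give cis-7-(benzyloxy)-1-(2,6-dimethoxyphenyl)-4-methoxy-5-methyl-2,3-dihydro-1H-indene-1,2-diol F7 (racemic), and NaIO4 in THF/H2O should cleave F7 to 13.

**Further compounds**

F1 | step 6 | 5-{[5-(benzyloxy)-2-methoxy-3-methylphenyl]methyl}-2,2-dimethyl-1,3-dioxane-4,6-dione | COc1c(C)cc(OCc2ccccc2)cc1CC1C(=O)OC(C)(C)OC1=O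
F2 | step 6 | 7-(benzyloxy)-4-methoxy-5-methyl-2,3-dihydro-1H-inden-1-one | O=C1CCc2c(OC)c(C)cc(OCc3ccccc3)c21
F3 | step 6 | 4-(benzyloxy)-7-methoxy-6-methyl-1H-inden-3-yl trifluoromethanesulfonate | COc1c(C)cc(OCc2ccccc2)c2c1CC=C2OS(=O)(=O)C(F)(F)F
F4 | step 11 | 2-[3-(benzyloxy)-2-(2,6-dimethoxybenzoyl)-6-methoxy-5-methylphenyl]acetic acid | COc1cccc(OC)c1C(=O)c1c(OCc2ccccc2)cc(C)c(OC)c1CC(=O)O
F5 | step 11 | 2-[3-(benzyloxy)-2-(2,6-dimethoxybenzoyl)-6-methoxy-5-methylphenyl]-N-methoxy-N-methylacetamide | COc1cccc(OC)c1C(=O)c1c(OCc2ccccc2)cc(C)c(OC)c1CC(=O)N(C)OC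
F6 | step 11 | 1-{3-(benzyloxy)-2-[(2,6-dimethoxyphenyl)(hydroxy)methyl]-6-methoxy-5-methylphenyl}-2-[3-(benzyloxy)-2-(2,6-dimethoxybenzoyl)-6-methoxy-5-methylphenyl]ethan-1-one (racemic) | COc1cccc(OC)c1C(=O)c1c(OCc2ccccc2)cc(C)c(OC)c1CC(=O)c1c(OC)c(C)cc(OCc2ccccc2)c1C(O)c1c(OC)cccc1OC
F7 | step 7 | cis-7-(benzyloxy)-1-(2,6-dimethoxyphenyl)-4-methoxy-5-methyl-2,3-dihydro-1H-indene-1,2-diol (racemic, one enantiomer drawn) | COc1cccc(OC)c1[C@]1(O)[C@@H](O)Cc2c(OC)c(C)cc(OCc3ccccc3)c21
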